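# Total synthesis of Lychnophorolide B

**Assumptions (one line each)**
- The ester in the given SMILES, `OC(=O)/C(C)=C/C`, has the carbonyl trans to the β-methyl, so it is a tigloyl (E) ester, and tigloyl chloride is used.
- (R)-Citramalic acid is taken as commercially available.

## Retrosynthetic overview
1. Target ⇐ C15 silyl ether **25** ⇐ photoredox/Cr-catalysed intramolecular allylation of bromo-enal **24**. This one step forms the C6–C7 bond, the exocyclic methylene, the trans-γ-lactone and the 10-membered ring.
2. **24** ⇐ cross-metathesis of a C8-vinyl group with methyl 2-(bromomethyl)acrylate, plus MnO2 oxidation of the C6 allylic alcohol.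
3. The 3(2H)-furanone ring is formed first, by base-mediated 5-endo-dig cyclisation of α'-hydroxy-ynone **19**.
4. **19** ⇐ Weinreb amide **8** + lithium acetylide of E-enyne **18**.
   - **8** comes from (R)-citramalic acid, which supplies C10. C8 is set by C10-OH-directed 1,3-syn reduction.
   - **18** comes from 2-butyne-1,4-diol by hydroalumination/iodination and Sonogashira coupling.
5. Ring order: furanone first, then macrocycle and lactone together in the photochemical step.

## Route

**Step 1**
Reactants: **1** (R)-citramalic acid; **2** N,O-dimethylhydroxylamine·HCl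
Product: **3** bis-Weinreb amide of (R)-citramalic acid
Conditions: **2** (2.5 equiv), EDC·HCl, HOBt, i-Pr2NEt, CH2Cl2/DMF, 0 °C → rt
Reagents that add atoms: **2**, CNOC.Cl
Why: Carbodiimide amidation of both carboxylic acids; the C10 stereocentre (R) is untouched.

**Step 2**
Reactants: **3**; **4** vinylmagnesium bromide
Product: **5** C8 vinyl ketone with the C1 Weinreb amide retained
Conditions: **4** (2.6 equiv), THF, −78 → −20 °C; cold NH4Cl quench
Reagents that add atoms: **4**, C=C[Mg]Br
Why: Weinreb ketone synthesis. The unhindered CH2-bound C8 amide reacts in preference to the α-quaternary, alkoxide-chelated C1 amide, and the stable Mg chelate stops at the ketone.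

**Step 3**
Reactants: **5**
Product: **6** syn-1,3-diol (2R,4S)
Conditions: Et2BOMe, NaBH4, THF/MeOH 4:1, −78 °C
Reagents that add atoms: none
Why: Narasaka–Prasad reduction. The boron chelate between the C10 oxygen and the C8 carbonyl gives axial hydride delivery, which sets C8 (S) syn to the existing C10 (R) stereocentre.

**Step 4**
Reactants: **6**; **7** tigloyl chloride
Product: **8** C8 tiglate, with the tertiary C10-OH free
Conditions: **7** (1.3 equiv), pyridine, cat. DMAP, CH2Cl2, 0 °C
Reagents that add atoms: **7**, C/C=C(\C)C(=O)Cl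
Why: Acylation is chemoselective for the secondary allylic alcohol over the hindered tertiary alcohol; no stereocentre is affected.

**Step 5**
Reactants: **9** 2-butyne-1,4-diol; **10** TBDPSCl
Product: **11** 4-(TBDPS-oxy)but-2-yn-1-ol
Conditions: **9** (3 equiv), **10** (1 equiv), imidazole, DMF, 0 °C
Reagents that add atoms: **10**, CC(C)(C)[Si](Cl)(c1ccccc1)c1ccccc1
Why: Statistical mono-silylation, with excess diol recycled, differentiates the C15 and C6 oxygens.

**Step 6**
Reactants: **11**; **12** iodine
Product: **13** (Z)-3-iodo-4-(TBDPS-oxy)but-2-en-1-ol (I cis to CH2OH)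
Conditions: Red-Al, Et2O/THF, 0 °C; then EtOAc; then **12**, −78 °C
Reagents that add atoms: **12**, II
Why: The free alcohol directs trans-hydroalumination so that Al sits on the distal carbon (C4); I2 replaces Al with retention, which fixes the C3/C6-cis geometry needed later.

**Step 7**
Reactants: **13**; **14** TBSCl
Product: **15** TBS ether of **13**
Conditions: **14**, imidazole, DMF, rt
Reagents that add atoms: **14**, CC(C)(C)[Si](C)(C)Cl
Why: Protecting C6-O prevents the later Z-enynol → furan cycloisomerisation and is removable selectively over TBDPS.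

**Step 8**
Reactants: **15**; **16** trimethylsilylacetylene
Product: **17** TMS-enyne
Conditions: **16**, Pd(PPh3)2Cl2 (3 mol%), CuI (5 mol%), Et3N, THF, rt
Reagents that add atoms: **16**, C[Si](C)(C)C#C
Why: Sonogashira coupling proceeds with retention of alkene geometry.

**Step 9**
Reactants: **17**
Product: **18** terminal E-enyne
Conditions: K2CO3, MeOH/THF, 0 °C, 20 min
Reagents that add atoms: none
Why: The C-silyl alkyne is cleaved selectively under mild base, and the O-silyl ethers survive.

**Step 10**
Reactants: **8**; **18**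
Product: **19** α'-hydroxy ynone
Conditions: **18** (2.4 equiv), n-BuLi (2.4 equiv), THF, −78 °C; add **8**; −78 → −20 °C
Reagents that add atoms: none
Why: Weinreb ketone synthesis. The first equivalent of acetylide or base deprotonates the C10-OH, and the chelated intermediate stops at the ynone.

**Step 11**
Reactants: **19**
Product: **20** 3(2H)-furanone
Conditions: DBU (0.2 equiv), CH2Cl2, 0 °C → rt
Reagents that add atoms: none
Why: Base-mediated 5-endo-dig oxa-cyclisation of the tertiary alkoxide onto the ynone β-carbon builds the furanone. C10 is not involved in the bond-forming event, so its configuration is unchanged, and the alkene geometry is retained.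

**Step 12**
Reactants: **20**
Product: **21** C6 allylic alcohol
Conditions: CSA (0.2 equiv), MeOH/CH2Cl2 1:1, 0 °C
Reagents that add atoms: none
Why: Acid methanolysis removes the primary TBS ether selectively; TBDPS, the tiglate and the furanone are stable.

**Step 13**
Reactants: **21**; **22** methyl 2-(bromomethyl)acrylate
Product: **23** 2-(bromomethyl)enoate (E/Z mixture) with free C6-OH
Conditions: **22** (5 equiv), Hoveyda–Grubbs II (5 mol%), CH2Cl2, 40 °C
Reagents that add atoms: **22**, C=C(CBr)C(=O)OC
Why: Cross-metathesis of the terminal vinyl group with an acrylate partner. The E/Z geometry is irrelevant because the allylchromium formed later equilibrates.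

**Step 14**
Reactants: **23**
Product: **24** Z-enal bromide
Conditions: MnO2 (20 equiv), CH2Cl2, rt, dark; used immediately
Reagents that add atoms: none
Why: Chemoselective oxidation of the primary allylic alcohol. The alkene geometry is unchanged, with C6 cis to C3.

**Step 15**
Reactants: **24**
Product: **25** C15 TBDPS ether of the target
Conditions: CrCl3 (20 mol%), 4CzIPN (2 mol%), Hantzsch ester (2 equiv), MeCN/THF 1:1, 0.003 M (substrate added over 6 h), blue LEDs (455 nm), 25 °C; PPTS work-up
Reagents that add atoms: none
Why: Proposed new method: a light-driven, catalytic-Cr macrocyclic Nozaki–Hiyama–Kishi-type allylation. The reductively quenched photocatalyst reduces Cr(III) to Cr(II), or the allylic bromide directly, and Cr(II) captures the allyl radical to give an allylchromium(III). This adds to the C6 aldehyde through a chair Zimmerman–Traxler transition state (E-allyl, aldehyde substituent equatorial), which gives the anti adduct (C5 and C8 trans, i.e. the trans-lactone). Facial selectivity comes from the C8 stereocentre and the conformation of the Z-enal/furanone macrocycle, with no chiral catalyst. The Cr-alkoxide then lactonises onto the methyl ester, releasing Cr(III)–OMe, which is reduced by the photocycle. The closest known reactions are the stoichiometric intramolecular NHK macrocyclisation and intermolecular Cr/photoredox allylation of aldehydes.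

**Step 16**
Reactants: **25**
Product: **26** Lychnophorolide B
Conditions: HF·pyridine, THF/pyridine, 0 °C → rt
Reagents that add atoms: none
Why: Fluoride-mediated desilylation frees the primary allylic alcohol; the lactone, tiglate and furanone survive buffered HF.

## Compound list
1 | (R)-citramalic acid | `C[C@@](O)(CC(=O)O)C(=O)O` | starting material
2 | N,O-dimethylhydroxylamine hydrochloride | `CNOC.Cl` | starting material
3 | (2R)-2-hydroxy-N1,N4-dimethoxy-N1,N4,2-trimethylbutanediamide | `C[C@@](O)(CC(=O)N(C)OC)C(=O)N(C)OC` | intermediate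
4 | vinylmagnesium bromide | `C=C[Mg]Br` | starting material
5 | (2R)-2-hydroxy-N-methoxy-N,2-dimethyl-4-oxohex-5-enamide | `C[C@@](O)(CC(=O)C=C)C(=O)N(C)OC` | intermediate
6 | (2R,4S)-2,4-dihydroxy-N-methoxy-N,2-dimethylhex-5-enamide | `C[C@@](O)(C[C@H](O)C=C)C(=O)N(C)OC` | intermediate
7 | tigloyl chloride | `C/C=C(\C)C(=O)Cl` | starting material
8 | (2R,4S)-2-hydroxy-N-methoxy-N,2-dimethyl-4-(tigloyloxy)hex-5-enamide | `C[C@@](O)(C[C@H](OC(=O)/C(C)=C/C)C=C)C(=O)N(C)OC` | intermediate
9 | 2-butyne-1,4-diol | `OCC#CCO` | starting material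
10 | TBDPSCl | `CC(C)(C)[Si](Cl)(c1ccccc1)c1ccccc1` | starting material
11 | 4-(TBDPS-oxy)but-2-yn-1-ol | `OCC#CCO[Si](c1ccccc1)(c1ccccc1)C(C)(C)C` | intermediate
12 | iodine | `II` | starting material
13 | (Z)-3-iodo-4-(TBDPS-oxy)but-2-en-1-ol | `OC/C=C(\I)CO[Si](c1ccccc1)(c1ccccc1)C(C)(C)C` | intermediate
14 | TBSCl | `CC(C)(C)[Si](C)(C)Cl` | starting material
15 | TBS ether of 13 | `CC(C)(C)[Si](C)(C)OC/C=C(\I)CO[Si](c1ccccc1)(c1ccccc1)C(C)(C)C` | intermediate
16 | trimethylsilylacetylene | `C[Si](C)(C)C#C` | starting material
17 | TMS-enyne | `CC(C)(C)[Si](C)(C)OC/C=C(/CO[Si](c1ccccc1)(c1ccccc1)C(C)(C)C)C#C[Si](C)(C)C` | intermediate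
18 | terminal E-enyne (alkyne cis to CH2OTBS) | `CC(C)(C)[Si](C)(C)OC/C=C(/CO[Si](c1ccccc1)(c1ccccc1)C(C)(C)C)C#C` | intermediate
19 | α'-hydroxy ynone | `C[C@@](O)(C[C@H](OC(=O)/C(C)=C/C)C=C)C(=O)C#C/C(CO[Si](c1ccccc1)(c1ccccc1)C(C)(C)C)=C\CO[Si](C)(C)C(C)(C)C` | intermediate
20 | (2R)-2-methyl-2-[(2S)-2-(tigloyloxy)but-3-en-1-yl]-5-[(Z)-4-(TBS-oxy)-1-(TBDPS-oxy)but-2-en-2-yl]furan-3(2H)-one | `CC(C)(C)[Si](C)(C)OC/C=C(/CO[Si](c1ccccc1)(c1ccccc1)C(C)(C)C)C1=CC(=O)[C@@](C)(C[C@H](OC(=O)/C(C)=C/C)C=C)O1` | intermediate
21 | C6 free allylic alcohol | `OC/C=C(/CO[Si](c1ccccc1)(c1ccccc1)C(C)(C)C)C1=CC(=O)[C@@](C)(C[C@H](OC(=O)/C(C)=C/C)C=C)O1` | intermediate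
22 | methyl 2-(bromomethyl)acrylate | `C=C(CBr)C(=O)OC` | starting material
23 | 2-(bromomethyl)enoate alcohol | `OC/C=C(/CO[Si](c1ccccc1)(c1ccccc1)C(C)(C)C)C1=CC(=O)[C@@](C)(C[C@H](OC(=O)/C(C)=C/C)C=C(CBr)C(=O)OC)O1` | intermediate
24 | Z-enal bromo-enoate | `O=C/C=C(/CO[Si](c1ccccc1)(c1ccccc1)C(C)(C)C)C1=CC(=O)[C@@](C)(C[C@H](OC(=O)/C(C)=C/C)C=C(CBr)C(=O)OC)O1` | intermediate
25 | TBDPS ether of Lychnophorolide B | `C=C1C(=O)O[C@@H]2/C=C(/CO[Si](c4ccccc4)(c4ccccc4)C(C)(C)C)C3=CC(=O)[C@@](C)(C[C@H](OC(=O)/C(C)=C/C)[C@@H]12)O3` | intermediate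
26 | Lychnophorolide B | `C=C1C(=O)O[C@@H]2/C=C(/CO)C3=CC(=O)[C@@](C)(C[C@H](OC(=O)/C(C)=C/C)[C@@H]12)O3` | target

## Totals
- **Total steps:** 16.
- **Longest linear sequence:** 12 steps, starting from 2-butyne-1,4-diol. The branch from (R)-citramalic acid is 11 steps.

## Three steps most likely to fail
1. **Step 15 (new photo-Cr macrocyclisation).** Risks are over-reduction or photodecomposition of the Z-enal/furanone, and the wrong C6/C7 diastereomer.
   - Fallback (known chemistry): stoichiometric CrCl2 with cat. NiCl2 in DMF/THF at high dilution, the classical thermal NHK macrocyclisation of the same bromo-aldehyde, followed by acid-promoted lactonisation.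
2. **Step 3 (C8 stereocentre by 1,3-syn reduction of the tertiary-β-hydroxy ketone).** The syn:anti ratio may be poor.
   - Fallback: Evans–Saksena reduction with Me4NBH(OAc)3 to give the anti-diol, then Mitsunobu esterification of C8-OH with tiglic acid (DIAD, PPh3). This inverts C8 and installs the tiglate in one step, replacing Steps 3 and 4.
3. **Step 13 (cross-metathesis with the reactive 2-(bromomethyl)acrylate).** The allylic bromide may poison the Ru catalyst or give low conversion.
   - Fallback: reorder to do the MnO2 oxidation first, then cross-metathesis with methyl 2-(hydroxymethyl)acrylate. Convert the new allylic alcohol to the bromide with CBr4/PPh3 (Appel).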